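**Retrosynthetic overview**

1. Locants: carbocycle C1–C10 (C1=C10 enoate, C4 bears C15H2OH, C6 bears the lactone O, C7 is the fusion CH, C8 bears the isobutyrate); lactone C11 (α), C12 (C=O), C13 (=CH2); ester carbon C14. Target 23 ⇐ silyl ether 22 ⇐ ring-closing metathesis at C1=C10 of lactone diene 21 (ten-membered ring, formed last).
2. γ-Lactone ring (formed first) ⇐ bond C11–C7 by 5-exo attack of a phosphonoacetate carbanion, tethered as the C6 ester, on the C7–C8 epoxide of acyclic 18, then olefination with formaldehyde (C13) in the same flask.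
3. Enabling feature: in the lactone ring (O6–C6–C7–C11–C12) the β-carbon C7 lies between two oxygen-bearing carbons, ring C6 and exocyclic C8, with C11 and O8 anti across C7–C8. This is the imprint of an erythro trans-2,3-epoxy alcohol acylated on O6; the exocyclic C11=C13 is the imprint of a phosphonate.
4. Epoxy alcohol 16 ⇐ Sharpless epoxidation of (6R,E)-allylic alcohol 15 ⇐ catalytic asymmetric alkenylzinc addition of enyne ester 12 (C7–C10, C14) to aldehyde 8 (C1–C6, C15).
5. C4 of 8 ⇐ Evans alkylation of a hex-5-enoyl oxazolidinone with tert-butyl bromoacetate; 12 ⇐ trimethyl phosphonoacetate, propargyl bromide and formaldehyde.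

Key step: step 11

Remark (assumption): (−)-MIB is taken to transfer the alkenyl group to the Si face of aldehyde 8, as with other unbranched aliphatic aldehydes; the D-(−)-tartrate epoxidation of step 9 is matched only for the (6R) carbinol and removes any (6S) epimer.

**Route**

Step 1
Reactants: 1 (R)-4-benzyl-1,3-oxazolidin-2-one; 2 hex-5-enoyl chloride
Product: 3 (R)-4-benzyl-3-(hex-5-enoyl)-1,3-oxazolidin-2-one
Conditions: n-BuLi, THF, −78 °C; then 2, −78 → 0 °C
Reagents that add atoms: none
Why: N-acylation of the lithiated oxazolidinone by an acid chloride is the standard entry to an Evans imide and forms no stereocentre.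

Step 2
Reactants: 3 (R)-4-benzyl-3-(hex-5-enoyl)-1,3-oxazolidin-2-one; 4 tert-butyl bromoacetate
Product: 5 tert-butyl (3S)-3-{[(4R)-4-benzyl-2-oxo-1,3-oxazolidin-3-yl]carbonyl}hept-6-enoate
Conditions: NaN(SiMe3)2, THF, −78 °C; then 4, −78 → −40 °C
Reagents that add atoms: none
Why: Evans alkylation, in which the chelated Z-sodium enolate is attacked by the activated bromide on the face away from the benzyl group, sets C4 as (S).

Step 3
Reactants: 5 tert-butyl (3S)-3-{[(4R)-4-benzyl-2-oxo-1,3-oxazolidin-3-yl]carbonyl}hept-6-enoate
Product: 6 tert-butyl (3S)-3-(hydroxymethyl)hept-6-enoate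
Conditions: LiBH4, MeOH (1 equiv), THF, 0 °C
Reagents that add atoms: none
Why: LiBH4 reduces the activated exocyclic imide carbonyl and spares the hindered tert-butyl ester, so the auxiliary is released and C15 appears as CH2OH without touching C4.

Step 4
Reactants: 6 tert-butyl (3S)-3-(hydroxymethyl)hept-6-enoate
Product: 7 tert-butyl (3S)-3-{[(tert-butyldimethylsilyl)oxy]methyl}hept-6-enoate
Conditions: TBSCl, imidazole, DMF, rt
Reagents that add atoms: tert-butyldimethylsilyl chloride, CC(C)(C)[Si](C)(C)Cl
Why: Silylation of the primary alcohol masks O15 until the last step and prevents lactonisation onto the ester.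

Step 5
Reactants: 7 tert-butyl (3S)-3-{[(tert-butyldimethylsilyl)oxy]methyl}hept-6-enoate
Product: 8 (3S)-3-{[(tert-butyldimethylsilyl)oxy]methyl}hept-6-enal
Conditions: DIBAL-H (1.1 equiv), CH2Cl2, −78 °C; Rochelle salt
Reagents that add atoms: none
Why: Partial reduction of the ester by DIBAL-H at low temperature, where the tetrahedral aluminium acetal survives until work-up, should give the C6 aldehyde with the β-stereocentre C4 untouched.

Step 6
Reactants: 9 trimethyl phosphonoacetate; 10 propargyl bromide
Product: 11 methyl 2-(dimethoxyphosphoryl)pent-4-ynoate (racemic)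
Conditions: NaH, THF, 0 °C; then 10, 0 °C → rt (9 in excess)
Reagents that add atoms: none
Why: SN2 C-alkylation of the sodium phosphonoacetate by the propargylic bromide, with excess 9 to suppress double alkylation.

Step 7
Reactants: 11 methyl 2-(dimethoxyphosphoryl)pent-4-ynoate
Product: 12 methyl 2-methylidenepent-4-ynoate
Conditions: 37 % aq. HCHO, K2CO3, THF/H2O, rt
Reagents that add atoms: formaldehyde, C=O
Why: Horner–Wadsworth–Emmons olefination with formaldehyde turns the α-substituted phosphonoacetate into the 2-substituted acrylate under conditions too mild to isomerise the skipped enyne.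

Step 8
Reactants: 12 methyl 2-methylidenepent-4-ynoate; 8 (3S)-3-{[(tert-butyldimethylsilyl)oxy]methyl}hept-6-enal
Product: 15 methyl (4E,6R,8S)-8-{[(tert-butyldimethylsilyl)oxy]methyl}-6-hydroxy-2-methylidenedodeca-4,11-dienoate, via E-alkenylborane 13 (not isolated), via alkenyl(methyl)zinc 14 (not isolated)
Conditions: 12, Cy2BH, toluene, 0 °C → rt; Me2Zn, −78 °C; (−)-MIB (5 mol %), then 8, −20 → 0 °C; aq. NH4Cl
Reagents that add atoms: none
Why: syn-Hydroboration of the terminal alkyne fixes the E geometry of C7=C8, boron-to-zinc exchange gives the alkenylzinc, and the amino-alcohol-catalysed asymmetric alkenylzinc addition to the aldehyde delivers the alkenyl group to the Si face, which sets C6 as (R) under catalyst control.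

Step 9
Reactants: 15 methyl (4E,6R,8S)-8-{[(tert-butyldimethylsilyl)oxy]methyl}-6-hydroxy-2-methylidenedodeca-4,11-dienoate
Product: 16 methyl 2-({(2R,3R)-3-[(1R,3S)-3-{[(tert-butyldimethylsilyl)oxy]methyl}-1-hydroxyhept-6-en-1-yl]oxiran-2-yl}methyl)prop-2-enoate (erythro trans-epoxy alcohol; 6R,7R,8R by ring locants)
Conditions: Ti(OiPr)4 (10 mol %), D-(−)-DIPT (14 mol %), t-BuOOH (1.5 equiv), 4 Å MS, CH2Cl2, −20 °C
Reagents that add atoms: tert-butyl hydroperoxide, CC(C)(C)OO
Why: Sharpless asymmetric epoxidation, for which the (6R) carbinol is the fast, matched substrate of the D-(−)-tartrate catalyst, sets C7 and C8 by reagent control as the erythro trans-epoxide, spares the electron-poor acrylate and the remote vinyl group, and leaves any (6S) epimer behind by kinetic resolution.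

Step 10
Reactants: 16 erythro trans-epoxy alcohol; 17 (diethoxyphosphoryl)acetic acid
Product: 18 diethylphosphonoacetate ester of 16 at O6 (configuration unchanged)
Conditions: DCC, DMAP (10 mol %), CH2Cl2, 0 °C → rt
Reagents that add atoms: none
Why: Steglich esterification acylates the secondary alcohol under neutral conditions that neither open the epoxide nor allow Payne rearrangement.

Step 11
Reactants: 18 diethylphosphonoacetate ester of 16
Product: 20 methyl (4R)-4-hydroxy-2-methylidene-4-[(2R,3R)-2-[(2S)-2-{[(tert-butyldimethylsilyl)oxy]methyl}hex-5-en-1-yl]-4-methylidene-5-oxooxolan-3-yl]butanoate (trans α-methylene lactone with free C8–OH), via phosphono-lactone potassium enolate 19 (not isolated)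
Conditions: KOtBu (1.05 equiv), THF/t-BuOH (4:1), 0 → 35 °C; then (CH2O)n, 0 °C → rt; aq. NH4Cl
Reagents that add atoms: formaldehyde (from paraformaldehyde), C=O
Why: Proposed new method: tert-butoxide generates the phosphonoacetate carbanion, whose carbon C11 opens the epoxide at the proximal carbon C7 by backside (SN2) attack while the oxygen stays on C8, the alkoxide is protonated by tert-butanol, the more acidic C11–H of the new α-phosphono lactone is deprotonated in turn, and this carbanion olefinates formaldehyde (Horner–Wadsworth–Emmons) to give C11=C13 with loss of diethyl phosphate. The closest known reactions are the butenolide synthesis by intramolecular Horner–Wadsworth–Emmons reaction of phosphonoacetates of α-hydroxy ketones (same ester tether and same bond, carbonyl instead of epoxide as electrophile), Stork-type cyclisations of stabilised carbanions onto epoxides, the opening of epoxides by phosphonoacetate anions that starts the Wadsworth–Emmons cyclopropanation, and the methylenation of α-phosphono lactones; the sequence on an ester-tethered 2,3-epoxy alcohol has not been shown. The lactone ring closes in the 5-exo-tet mode. C7 is formed with inversion and is therefore dictated by the Sharpless epoxide, C8 keeps its configuration because its C–O bond is not broken, and the erythro epoxy ester thus gives the trans-fused lactone with C11 and O8 anti, as the target requires. The step needs attack at C7 and not 6-endo attack at C8, which the short O6–C12–C11 tether secures because only C7 can be reached collinearly to its C–O bond within a small ring, as in the C2-selective delivery of carbamate or carbonate nucleophiles from the hydroxyl group of 2,3-epoxy alcohols. It also needs the C8 oxygen to stay away from the C14 ester, from C12 and from phosphorus, which is secured by the protic co-solvent, by storage of the base as the non-electrophilic phosphono-enolate and by a temperature far below that of the phosphoryl shift that leads to cyclopropanes.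

Step 12
Reactants: 20 trans α-methylene lactone with free C8–OH
Product: 21 C8 isobutyrate of 20 (4S,6R,7S,8R by ring locants)
Conditions: (i-PrCO)2O, DMAP (10 mol %), pyridine, CH2Cl2, 0 °C
Reagents that add atoms: isobutyric anhydride, CC(C)C(=O)OC(=O)C(C)C
Why: DMAP-catalysed acylation of the secondary alcohol by the anhydride should be fast enough at 0 °C to outrun lactonisation of the γ-hydroxy ester onto C14 and translactonisation.

Step 13
Reactants: 21 C8 isobutyrate of 20
Product: 22 tert-butyldimethylsilyl ether of the target at O15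
Conditions: second-generation Hoveyda–Grubbs catalyst (15 mol %), 1,4-benzoquinone (30 mol %), toluene (1 mM), 90 °C
Reagents that add atoms: none
Why: Ring-closing metathesis of the terminal vinyl group with the 2-substituted acrylate should close the ten-membered ring, which can hold C1=C10 only with C2 and C9 cis, i.e. as the (E)-enoate that metathesis of 2-substituted acrylates also prefers.

Step 14
Reactants: 22 tert-butyldimethylsilyl ether of the target
Product: 23 methyl (3aS,4R,6E,10S,11aR)-10-(hydroxymethyl)-3-methylidene-4-[(2-methylpropanoyl)oxy]-2-oxo-2,3,3a,4,5,8,9,10,11,11a-decahydrocyclodeca[b]furan-6-carboxylate (CNP0251148.1)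
Conditions: HF·pyridine, pyridine/THF, 0 °C → rt
Reagents that add atoms: none
Why: Fluoride cleaves the primary silyl ether under buffered, non-basic conditions that leave the α-methylene lactone, both esters and the enoate geometry untouched.

**Compound list**

1 | (R)-4-benzyl-1,3-oxazolidin-2-one | O=C1N[C@H](Cc2ccccc2)CO1 | starting material
2 | hex-5-enoyl chloride | C=CCCCC(Cl)=O | starting material
3 | (R)-4-benzyl-3-(hex-5-enoyl)-1,3-oxazolidin-2-one | C=CCCCC(=O)N1C(=O)OC[C@H]1Cc1ccccc1 | intermediate
4 | tert-butyl bromoacetate | CC(C)(C)OC(=O)CBr | starting material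
5 | tert-butyl (3S)-3-{[(4R)-4-benzyl-2-oxo-1,3-oxazolidin-3-yl]carbonyl}hept-6-enoate | C=CCC[C@@H](CC(=O)OC(C)(C)C)C(=O)N1C(=O)OC[C@H]1Cc1ccccc1 | intermediate
6 | tert-butyl (3S)-3-(hydroxymethyl)hept-6-enoate | C=CCC[C@H](CO)CC(=O)OC(C)(C)C | intermediate
7 | tert-butyl (3S)-3-{[(tert-butyldimethylsilyl)oxy]methyl}hept-6-enoate | C=CCC[C@H](CO[Si](C)(C)C(C)(C)C)CC(=O)OC(C)(C)C | intermediate
8 | (3S)-3-{[(tert-butyldimethylsilyl)oxy]methyl}hept-6-enal | C=CCC[C@H](CO[Si](C)(C)C(C)(C)C)CC=O | intermediate
9 | trimethyl phosphonoacetate | COC(=O)CP(=O)(OC)OC | starting material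
10 | propargyl bromide (3-bromoprop-1-yne) | C#CCBr | starting material
11 | methyl 2-(dimethoxyphosphoryl)pent-4-ynoate (racemic) | COC(=O)C(CC#C)P(=O)(OC)OC | intermediate
12 | methyl 2-methylidenepent-4-ynoate | C#CCC(=C)C(=O)OC | intermediate
13 | methyl (4E)-5-(dicyclohexylboranyl)-2-methylidenepent-4-enoate | C=C(C/C=C/B(C1CCCCC1)C1CCCCC1)C(=O)OC | intermediate
14 | [(1E)-4-(methoxycarbonyl)penta-1,4-dien-1-yl](methyl)zinc | C[Zn]/C=C/CC(=C)C(=O)OC | intermediate
15 | methyl (4E,6R,8S)-8-{[(tert-butyldimethylsilyl)oxy]methyl}-6-hydroxy-2-methylidenedodeca-4,11-dienoate | C=CCC[C@H](CO[Si](C)(C)C(C)(C)C)C[C@@H](O)/C=C/CC(=C)C(=O)OC | intermediate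
16 | methyl 2-({(2R,3R)-3-[(1R,3S)-3-{[(tert-butyldimethylsilyl)oxy]methyl}-1-hydroxyhept-6-en-1-yl]oxiran-2-yl}methyl)prop-2-enoate | C=CCC[C@H](CO[Si](C)(C)C(C)(C)C)C[C@@H](O)[C@H]1O[C@@H]1CC(=C)C(=O)OC | intermediate
17 | (diethoxyphosphoryl)acetic acid | CCOP(=O)(CC(=O)O)OCC | starting material
18 | diethylphosphonoacetate ester of 16 at O6 | C=CCC[C@H](CO[Si](C)(C)C(C)(C)C)C[C@@H](OC(=O)CP(=O)(OCC)OCC)[C@H]1O[C@@H]1CC(=C)C(=O)OC | intermediate
19 | potassium enolate of the trans α-(diethoxyphosphoryl)-γ-lactone with free C8–OH | CCOP(=O)(OCC)[C-]1C(=O)O[C@H](C[C@@H](CO[Si](C)(C)C(C)(C)C)CCC=C)[C@H]1[C@H](O)CC(=C)C(=O)OC.[K+] | intermediate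
20 | methyl (4R)-4-hydroxy-2-methylidene-4-[(2R,3R)-2-[(2S)-2-{[(tert-butyldimethylsilyl)oxy]methyl}hex-5-en-1-yl]-4-methylidene-5-oxooxolan-3-yl]butanoate | C=C1C(=O)O[C@H](C[C@@H](CO[Si](C)(C)C(C)(C)C)CCC=C)[C@H]1[C@H](O)CC(=C)C(=O)OC | intermediate
21 | C8 isobutyrate of 20 | C=C1C(=O)O[C@H](C[C@@H](CO[Si](C)(C)C(C)(C)C)CCC=C)[C@H]1[C@H](OC(=O)C(C)C)CC(=C)C(=O)OC | intermediate
22 | O15 tert-butyldimethylsilyl ether of the target | C=C1C(=O)O[C@@H]2C[C@@H](CO[Si](C)(C)C(C)(C)C)CC/C=C(/C(=O)OC)C[C@@H](OC(=O)C(C)C)[C@@H]12 | intermediate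
23 | methyl (3aS,4R,6E,10S,11aR)-10-(hydroxymethyl)-3-methylidene-4-[(2-methylpropanoyl)oxy]-2-oxo-2,3,3a,4,5,8,9,10,11,11a-decahydrocyclodeca[b]furan-6-carboxylate | C=C1C(=O)O[C@@H]2C[C@@H](CO)CC/C=C(/C(=O)OC)C[C@@H](OC(=O)C(C)C)[C@@H]12 | target

**Count and risks**

Total steps: 14. Longest linear sequence: 12 (steps 1–5 and 8–14).

Steps most likely to fail:

1. Step 11 (proposed new method). The carbanion may attack C8 (6-endo); the nascent C8 alkoxide may be captured by the C14 ester, by C12 or by phosphorus before it is protonated; or the ester may not reach the s-cis rotamer needed for closure. The fallback uses the known titanocene epoxide–alkyne radical cyclisation followed by chromium oxidation. It sets out from 16. O-Propargylation (propargyl bromide, Ag2O, CH2Cl2) should give the propargyl ether F1. Cp2TiCl (trivalent titanium, made in the flask from Cp2TiCl2 and Zn dust, THF, rt) should open the epoxide homolytically, and the C7 radical should close 5-exo-dig onto the alkyne, trans to the C6 substituent. This forms the same C7–C11 bond and gives, after hydrogen transfer and work-up, the 3-methylidene-tetrahydrofuran alcohol F2. Acylation as in step 12 gives the isobutyrate F3. Oxidation of the allylic ether CH2 (C12) with CrO3·3,5-dimethylpyrazole (CH2Cl2, −20 °C) should give lactone 21, where the fallback rejoins the route.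

2. Step 13. Oligomerisation, or metathesis at the exocyclic methylene of the lactone, may compete with closure of the medium ring. The fallback moves the ring closure in front of the methylenation and sets out from 18. The cyclisation of step 11 is quenched with NH4Cl instead of formaldehyde, which should give the α-phosphono lactone F4 (both C11 epimers). Acylation as in step 12 gives the isobutyrate F5, which has only the two intended alkenes. Metathesis under the conditions of step 13 should give the macrocyclic phosphono lactone F6. K2CO3 with aqueous HCHO (THF, rt) then installs C13 and returns to 22.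

3. Step 8. Hydroboration may fail to discriminate between the alkyne and the acrylate, or facial control at C6 may be incomplete. The fallback replaces catalyst control by a chemoselective coupling plus kinetic resolution and sets out from 12. Hydrozirconation with Cp2Zr(H)Cl and iodination (I2) should give methyl (4E)-5-iodo-2-methylidenepent-4-enoate F7. Nozaki–Hiyama–Kishi coupling with 8 (CrCl2, NiCl2 cat., DMSO/THF) should give the allylic alcohol as both C6 epimers, F8. Under the conditions of step 9 only the (6R) epimer is epoxidised, which gives 16; the unreacted (6S) epimer is separated.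

Further compounds
F1 | step 11 | O6-propargyl ether of 16 | C=CCC[C@H](CO[Si](C)(C)C(C)(C)C)C[C@@H](OCC#C)[C@H]1O[C@@H]1CC(=C)C(=O)OC
F2 | step 11 | 3-methylidene-tetrahydrofuran analogue of 20 (C12 as CH2, free C8–OH) | C=C1CO[C@H](C[C@@H](CO[Si](C)(C)C(C)(C)C)CCC=C)[C@H]1[C@H](O)CC(=C)C(=O)OC
F3 | step 11 | C8 isobutyrate of F2 | C=C1CO[C@H](C[C@@H](CO[Si](C)(C)C(C)(C)C)CCC=C)[C@H]1[C@H](OC(=O)C(C)C)CC(=C)C(=O)OC
F4 | step 13 | trans α-(diethoxyphosphoryl)-γ-lactone with free C8–OH (C11 epimers) | CCOP(=O)(OCC)C1C(=O)O[C@H](C[C@@H](CO[Si](C)(C)C(C)(C)C)CCC=C)[C@H]1[C@H](O)CC(=C)C(=O)OC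
F5 | step 13 | C8 isobutyrate of F4 | CCOP(=O)(OCC)C1C(=O)O[C@H](C[C@@H](CO[Si](C)(C)C(C)(C)C)CCC=C)[C@H]1[C@H](OC(=O)C(C)C)CC(=C)C(=O)OC
F6 | step 13 | ten-membered-ring α-(diethoxyphosphoryl) lactone (22 with P(O)(OEt)2 and H on C11 in place of the methylidene) | CCOP(=O)(OCC)C1C(=O)O[C@@H]2C[C@@H](CO[Si](C)(C)C(C)(C)C)CC/C=C(/C(=O)OC)C[C@@H](OC(=O)C(C)C)[C@@H]12
F7 | step 8 | methyl (4E)-5-iodo-2-methylidenepent-4-enoate | C=C(C/C=C/I)C(=O)OC
F8 | step 8 | allylic alcohol 15 as a mixture of C6 epimers | C=CCC[C@H](CO[Si](C)(C)C(C)(C)C)CC(O)/C=C/CC(=C)C(=O)OC
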